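**Assumption:** the SMILES is read as (2S,3S,5S)-5-bromo-2-[(1R,3R,4R)-3-bromo-4-chloro-4-methylcyclohexyl]-2,6,6-trimethyloxan-3-yl acetate; methyl (R)-glycidate (L-serine-derived) is taken as the purchased chiral material.

## Retrosynthetic overview

1. Target ⇐ thermal diaxial→diequatorial 1,2-interchange of Br/Cl ⇐ anti-addition of BrCl to the cyclohexene of a bromo-oxane.
2. Oxane ring ⇐ 6-endo bromoetherification of a tertiary alcohol onto the prenyl alkene (sets C5–Br).
3. Tertiary carbinol ⇐ Felkin-type methyl addition to an α-acetoxy ketone; the acetate stereocentre ⇐ Mitsunobu inversion of an α-ketol.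
4. Cyclohexene ⇐ Diels–Alder of isoprene with a chiral α′-hydroxy vinyl ketone, made in three steps from methyl (R)-glycidate (the only purchased stereocentre).
5. Ring order: cyclohexene (cycloaddition) first, oxane second, ring halogens last.

## Route

**Step 1**
Reactants: 1, methyl (R)-glycidate; 2, 2-methylprop-1-enylmagnesium bromide
Product: 3, methyl (2R)-2-hydroxy-5-methylhex-4-enoate
Conditions: 2 (1.3 equiv), CuI (10 mol%), THF, −40 °C; aq NH4Cl
Reagents that add atoms: 2-methylprop-1-enylmagnesium bromide, CC(C)=C[Mg]Br
Why: Cu-catalysed SN2 epoxide opening at the unsubstituted C3 of the glycidate; C2 is not touched, so the (R) centre is retained.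

**Step 2**
Reactants: 3; 4, N,O-dimethylhydroxylamine hydrochloride
Product: 5, (2R)-2-hydroxy-N-methoxy-N,5-dimethylhex-4-enamide
Conditions: 4 (2.5 equiv), i-PrMgCl (6 equiv), THF, −20 → 0 °C
Reagents that add atoms: N,O-dimethylhydroxylamine hydrochloride, CNOC.Cl
Why: Magnesium-amide aminolysis of the ester (Weinreb amide formation) tolerates the free α-hydroxyl as its alkoxide and does not affect the stereocentre.

**Step 3**
Reactants: 5; 6, vinylmagnesium bromide
Product: 7, (4R)-4-hydroxy-7-methylocta-1,6-dien-3-one
Conditions: 6 (3 equiv), THF, 0 °C; inverse quench into cold 1 M HCl; used directly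
Reagents that add atoms: vinylmagnesium bromide, C=C[Mg]Br
Why: Weinreb ketone synthesis; the chelated tetrahedral intermediate prevents over-addition, and the acidic inverse quench stops conjugate addition of the released amine to the enone.

**Step 4 (key cycloaddition; forms the cyclohexene)**
Reactants: 7; 8, isoprene
Product: 9, (2R)-2-hydroxy-5-methyl-1-[(1R)-4-methylcyclohex-3-en-1-yl]hex-4-en-1-one
Conditions: 8 (10 equiv), ZnCl2 (1.1 equiv), CH2Cl2, −40 → −20 °C
Reagents that add atoms: isoprene, C=CC(C)=C
Why: Lewis-acid Diels–Alder in which Zn chelation (reinforcing the internal O–H···O=C bond) holds the ketol syn-planar and s-cis, so isoprene adds "para" to the enone face anti to the prenyl CH2 (Masamune-type α′-hydroxy enone model), setting C1′ as R (dr about 8:1 expected; minor isomer removed by chromatography).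

**Step 5**
Reactants: 9; 10, acetic acid
Product: 11, (2S)-5-methyl-1-[(1R)-4-methylcyclohex-3-en-1-yl]-1-oxohex-4-en-2-yl acetate
Conditions: AcOH (2 equiv), PPh3, DIAD, THF, 0 °C → rt
Reagents that add atoms: acetic acid, CC(=O)O
Why: Mitsunobu reaction; SN2 displacement of the oxyphosphonium at the carbonyl-activated secondary carbon inverts it cleanly (R → S) and installs the acetate of the target in the same operation.

**Step 6**
Reactants: 11; 12, methyltitanium triisopropoxide
Product: 13, (2S,3S)-2-hydroxy-6-methyl-2-[(1R)-4-methylcyclohex-3-en-1-yl]hept-5-en-3-yl acetate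
Conditions: MeTi(Oi-Pr)3 (3 equiv, from MeLi + ClTi(Oi-Pr)3), CH2Cl2/Et2O, −30 °C → rt
Reagents that add atoms: methyltitanium triisopropoxide, C[Ti](OC(C)C)(OC(C)C)OC(C)C
Why: The non-basic, non-chelating titanium reagent adds to the ketone in preference to the ester and follows the polar Felkin–Anh/Cornforth model (C–OAc anti to the incoming methyl, attack past H), giving the 2S carbinol, which is the diastereomer opposite to the Cram-chelate product.

**Step 7 (forms the oxane)**
Reactants: 13; 14, N-bromosuccinimide
Product: 15, (2S,3S,5S)-5-bromo-2,6,6-trimethyl-2-[(1R)-4-methylcyclohex-3-en-1-yl]oxan-3-yl acetate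
Conditions: NBS (1.05 equiv), HFIP/CH2Cl2 (1:3), 4 Å MS, −20 → 0 °C
Reagents that add atoms: N-bromosuccinimide, O=C1CCC(=O)N1Br
Why: Bromoetherification in which the bromonium on the more reactive isopropylidene alkene is captured 6-endo (Markovnikov) by the tertiary OH through a chair with the cyclohexenyl equatorial and Br anti to oxygen (hence equatorial), which sets C5 as S.

**Step 8**
Reactants: 15; 16, bromine monochloride
Product: 17, (2S,3S,5S)-5-bromo-2-[(1R,3S,4S)-4-bromo-3-chloro-4-methylcyclohexyl]-2,6,6-trimethyloxan-3-yl acetate (trans-diaxial; obtained with some 18)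
Conditions: BrCl (1.05 equiv, CH2Cl2 solution), CH2Cl2, −78 °C, dark; chromatography
Reagents that add atoms: bromine monochloride, ClBr
Why: Electrophilic anti-addition in which the bromonium cis to the C1′ substituent is opened by chloride trans-diaxially at the secondary carbon (Fürst–Plattner) to give 17, plus some 18 from Markovnikov opening, while the bromonium on the other face gives the separable diaxial 3-bromo-4-chloro diastereomer, so about 35–45% of 17 + 18 is expected per pass.

**Step 9**
Reactants: 17 (with any 18 from step 8)
Product: 18, acetylcaespitol, (2S,3S,5S)-5-bromo-2-[(1R,3R,4R)-3-bromo-4-chloro-4-methylcyclohexyl]-2,6,6-trimethyloxan-3-yl acetate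
Conditions: toluene, solid NaHCO3, 100 °C, dark, sealed tube
Reagents that add atoms: none
Why: Thermal dyotropic (diaxial → diequatorial) rearrangement in which Br and Cl exchange carbons, each staying on its own face, so 4′-Br(ax)/3′-Cl(ax) becomes 3′-Br(eq)/4′-Cl(eq) with both centres fixed by those of 17, driven by chlorine preferring the tertiary carbon.

## Compound list

1 | methyl (R)-glycidate | COC(=O)[C@H]1CO1 | starting material
2 | 2-methylprop-1-enylmagnesium bromide | CC(C)=C[Mg]Br | starting material
3 | methyl (2R)-2-hydroxy-5-methylhex-4-enoate | O[C@H](CC=C(C)C)C(=O)OC | intermediate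
4 | N,O-dimethylhydroxylamine hydrochloride | CNOC.Cl | starting material
5 | (2R)-2-hydroxy-N-methoxy-N,5-dimethylhex-4-enamide | O[C@H](CC=C(C)C)C(=O)N(C)OC | intermediate
6 | vinylmagnesium bromide | C=C[Mg]Br | starting material
7 | (4R)-4-hydroxy-7-methylocta-1,6-dien-3-one | O[C@H](CC=C(C)C)C(=O)C=C | intermediate
8 | isoprene | C=CC(C)=C | starting material
9 | (2R)-2-hydroxy-5-methyl-1-[(1R)-4-methylcyclohex-3-en-1-yl]hex-4-en-1-one | O[C@H](CC=C(C)C)C(=O)[C@@H]1CCC(C)=CC1 | intermediate
10 | acetic acid | CC(=O)O | starting material
11 | (2S)-5-methyl-1-[(1R)-4-methylcyclohex-3-en-1-yl]-1-oxohex-4-en-2-yl acetate | CC(=O)O[C@@H](CC=C(C)C)C(=O)[C@@H]1CCC(C)=CC1 | intermediate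
12 | methyltitanium triisopropoxide | C[Ti](OC(C)C)(OC(C)C)OC(C)C | starting material (reagent, made in situ)
13 | (2S,3S)-2-hydroxy-6-methyl-2-[(1R)-4-methylcyclohex-3-en-1-yl]hept-5-en-3-yl acetate | CC(=O)O[C@@H](CC=C(C)C)[C@@](C)(O)[C@@H]1CCC(C)=CC1 | intermediate
14 | N-bromosuccinimide | O=C1CCC(=O)N1Br | starting material (reagent)
15 | (2S,3S,5S)-5-bromo-2,6,6-trimethyl-2-[(1R)-4-methylcyclohex-3-en-1-yl]oxan-3-yl acetate | CC(=O)O[C@H]1C[C@H](Br)C(C)(C)O[C@@]1(C)[C@@H]1CCC(C)=CC1 | intermediate
16 | bromine monochloride | ClBr | starting material (reagent)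
17 | (2S,3S,5S)-5-bromo-2-[(1R,3S,4S)-4-bromo-3-chloro-4-methylcyclohexyl]-2,6,6-trimethyloxan-3-yl acetate | CC(=O)O[C@H]1C[C@H](Br)C(C)(C)O[C@@]1(C)[C@@H]1CC[C@](C)(Br)[C@@H](Cl)C1 | intermediate
18 | acetylcaespitol, (2S,3S,5S)-5-bromo-2-[(1R,3R,4R)-3-bromo-4-chloro-4-methylcyclohexyl]-2,6,6-trimethyloxan-3-yl acetate | CC(=O)O[C@H]1C[C@H](Br)C(C)(C)O[C@@]1(C)[C@@H]1CC[C@@](C)(Cl)[C@H](Br)C1 | target

## Summary

Total steps: 9. Longest linear sequence: 9 (fully linear from methyl (R)-glycidate).

Three steps most likely to fail:

1. **Steps 8–9 (ring bromochlorination and halogen interchange).** The cyclohexene has little facial bias, so up to half the material goes to the wrong diaxial adduct, and the 17 → 18 equilibrium rests on the reported behaviour of the natural isocaespitol/caespitol pair as I recall it. Fallback: epoxidise 15 (mCPBA) and separate the epoxide anti to the C1′ substituent. Open it trans-diaxially with HBr at the tertiary carbon. Then chlorinate the resulting axial secondary alcohol (PPh3/NCS) with bromine participation, which generates only the required bromonium and leads to 17/18.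

2. **Step 7 (bromoetherification).** 5-exo oxolane formation, attack on the ring alkene and the C5 epimer all compete; yields of such bromo-oxanes are often modest. Fallback: reversible Hg(TFA)2-mediated cyclisation to the thermodynamic 6-membered organomercurial, followed by brominative demercuration (Br2, LiBr, pyridine).

3. **Step 6 (methyl addition to the α-acetoxy ketone).** Risks are incomplete Felkin selectivity, sluggish addition and acetyl migration. Fallback: add MeMgBr to the free ketol 9 under Cram-chelate control, which reliably gives the 2S carbinol but with the 3R alcohol. Cyclise as in step 7, then correct C3 by oxidation to the oxan-3-one and L-Selectride reduction to the axial alcohol, and acetylate.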